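**Retrosynthetic overview**

1. The strategy rests on the pyranone ring (ring B): O1–C2(=O)–C3H=C4H is an unsubstituted cis-acrylate bridge from the oxygen on C8a to C4a, so C2 and C3 can both be taken from the two-carbon unit of Ph3P=C=C=O (4).
2. Key disconnection: O1–C2 (addition of the phenol) and C3=C4 (intramolecular Wittig) of 8-acetyl-7-methoxycoumarin 6, leading back to salicylaldehyde 3; 3 comes from 2'-hydroxy-6'-methoxyacetophenone 1 by formylation at its one free position ortho to the hydroxyl.
3. Side chain on C8: the enol-ester C=C by loss of HNO2 from the β-nitro ester 12, the ester C–O from senecioyl chloride 11, the C–C bond by nitroaldol of arylglyoxal 8 with 2-nitropropane 9, and 8 by SeO2 oxidation of the acetyl group of 6.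
4. Ring order: benzene ring A is bought; ring B is the only ring formed (step 2); the side chain is completed last.

Key step: step 2

Remark on the chemistry: the target has no stereocentre and no configured acyclic double bond. The one stereocentre that appears (the carbinol carbon of 10 and 12) is carried as the racemate and is erased in step 6. Glyoxal 8 is drawn as the free aldehyde; its gem-diol 7 is the form present while water is in the flask.

**Route**

Step 1
Reactants: 1 2'-hydroxy-6'-methoxyacetophenone
Product: 3 3-acetyl-2-hydroxy-4-methoxybenzaldehyde, via benzylic alcohol 2 (not isolated)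
Conditions: MgCl2, Et3N, (CH2O)n, MeCN, reflux; then 1 M HCl
Reagents that add atoms: paraformaldehyde (as formaldehyde), C=O
Why: Magnesium-mediated ortho-formylation of a phenol (Casnati–Skattebøl reaction): the magnesium phenoxide of 1 delivers formaldehyde to C3', the only free carbon ortho to the oxygen and also para to the methoxy group, and the benzylic alkoxide of 2 is then oxidised to the aldehyde by a second formaldehyde through hydride transfer.

Step 2
Reactants: 3 3-acetyl-2-hydroxy-4-methoxybenzaldehyde; 4 (triphenylphosphoranylidene)ketene
Product: 6 8-acetyl-7-methoxycoumarin, via ylide ester 5 (not isolated)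
Conditions: 4 (1.1 equiv), toluene, reflux, argon
Reagents that add atoms: none
Why: The phenolic O–H of 3 adds across the C=C of the cumulated ylide 4 (protonation at carbon, then capture of the ketenyl phosphonium by the phenoxide) to give the ester-stabilised ylide 5, which forms bond O1–C2. The ylide carbon of 5 then attacks the formyl carbon held ortho to the ester oxygen, and cycloreversion of the oxaphosphetane expels Ph3PO and forms C3=C4. The closest known reaction type is the one-pot synthesis of coumarins from salicylaldehydes and (triphenylphosphoranylidene)ketene by addition and intramolecular Wittig olefination. Ring B is closed in 6-exo-trig fashion by the intramolecular Wittig step, the ring forces the new C3=C4 bond to be cis, and no stereocentre is created. The selectivity needed is olefination of the aldehyde and not of the acetyl group on the other side of the same oxygen; it is secured because an ester-stabilised ylide reacts far faster with an aldehyde than with a twisted aryl methyl ketone flanked by two ortho substituents. The medium is neutral and free of nucleophiles, so the ketone, the aryl methyl ether and the new lactone should remain untouched.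

Step 3
Reactants: 6 8-acetyl-7-methoxycoumarin
Product: 8 2-(7-methoxy-2-oxo-2H-chromen-8-yl)-2-oxoacetaldehyde, via glyoxal hydrate 7 (not isolated)
Conditions: SeO2, 1,4-dioxane–H2O (50:1), reflux; filtration; toluene azeotrope
Reagents that add atoms: selenium dioxide, O=[Se]=O; water, O (held only in 7 and given off again on drying)
Why: Riley oxidation: SeO2 attacks the enol of the aryl methyl ketone and converts CH3 into CHO, the molecule offering no other enolisable or allylic C–H, and the gem-diol 7 formed with the water present is dehydrated on azeotropic drying.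

Step 4
Reactants: 8 2-(7-methoxy-2-oxo-2H-chromen-8-yl)-2-oxoacetaldehyde; 9 2-nitropropane
Product: 10 racemic 8-(2-hydroxy-3-methyl-3-nitrobutanoyl)-7-methoxy-2H-chromen-2-one
Conditions: 9 (5 equiv), Et3N (0.2 equiv), THF, 0 °C to rt
Reagents that add atoms: none
Why: Henry (nitroaldol) reaction: the nitronate of 2-nitropropane adds to the formyl carbon of the glyoxal, which is far more electrophilic than the flanked aryl ketone or the lactone (as with glyoxylate esters), and the new carbinol centre is formed racemic and removed in step 6.

Step 5
Reactants: 10 racemic 8-(2-hydroxy-3-methyl-3-nitrobutanoyl)-7-methoxy-2H-chromen-2-one; 11 3-methylbut-2-enoyl chloride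
Product: 12 racemic 1-(7-methoxy-2-oxo-2H-chromen-8-yl)-3-methyl-3-nitro-1-oxobutan-2-yl 3-methylbut-2-enoate
Conditions: 11 (1.5 equiv), pyridine, DMAP (cat.), CH2Cl2, 0 °C to rt
Reagents that add atoms: none
Why: DMAP-catalysed esterification of a secondary alcohol with an acid chloride; pyridine is too weak a base to drive retro-nitroaldol cleavage quickly, and the tertiary nitro group and the lactone are inert to the acylating agent.

Step 6
Reactants: 12 racemic 1-(7-methoxy-2-oxo-2H-chromen-8-yl)-3-methyl-3-nitro-1-oxobutan-2-yl 3-methylbut-2-enoate
Product: 13 kimcuongin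
Conditions: DBU (1.5 equiv), CH2Cl2, 0 °C to rt
Reagents that add atoms: none
Why: E1cB elimination of nitrous acid from a β-nitro ketone: DBU removes the C–H alpha to the aryl ketone that carries the acyloxy group and the enolate expels nitrite from the tertiary carbon to give the tetrasubstituted enol-ester enone, while the nitro carbon has no hydrogen and so cannot lose the carboxylate toward a nitroalkene.

**Compound list**

1 | 2'-hydroxy-6'-methoxyacetophenone | CC(=O)c1c(O)cccc1OC | starting material
2 | 1-[2-hydroxy-3-(hydroxymethyl)-6-methoxyphenyl]ethan-1-one (formed in the flask in step 1) | CC(=O)c1c(OC)ccc(CO)c1O | intermediate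
3 | 3-acetyl-2-hydroxy-4-methoxybenzaldehyde | CC(=O)c1c(OC)ccc(C=O)c1O | intermediate
4 | (triphenylphosphoranylidene)ketene | O=C=C=P(c1ccccc1)(c1ccccc1)c1ccccc1 | starting material
5 | 2-acetyl-6-formyl-3-methoxyphenyl (triphenylphosphoranylidene)acetate (formed in the flask in step 2) | CC(=O)c1c(OC)ccc(C=O)c1OC(=O)C=P(c1ccccc1)(c1ccccc1)c1ccccc1 | intermediate
6 | 8-acetyl-7-methoxycoumarin (8-acetyl-7-methoxy-2H-chromen-2-one) | CC(=O)c1c(OC)ccc2ccc(=O)oc12 | intermediate
7 | 8-(2,2-dihydroxyacetyl)-7-methoxy-2H-chromen-2-one (formed in the flask in step 3) | COc1ccc2ccc(=O)oc2c1C(=O)C(O)O | intermediate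
8 | 2-(7-methoxy-2-oxo-2H-chromen-8-yl)-2-oxoacetaldehyde | COc1ccc2ccc(=O)oc2c1C(=O)C=O | intermediate
9 | 2-nitropropane | CC(C)[N+](=O)[O-] | starting material
10 | racemic 8-(2-hydroxy-3-methyl-3-nitrobutanoyl)-7-methoxy-2H-chromen-2-one | COc1ccc2ccc(=O)oc2c1C(=O)C(O)C(C)(C)[N+](=O)[O-] | intermediate
11 | 3-methylbut-2-enoyl chloride (senecioyl chloride) | CC(C)=CC(=O)Cl | starting material
12 | racemic 1-(7-methoxy-2-oxo-2H-chromen-8-yl)-3-methyl-3-nitro-1-oxobutan-2-yl 3-methylbut-2-enoate | COc1ccc2ccc(=O)oc2c1C(=O)C(OC(=O)C=C(C)C)C(C)(C)[N+](=O)[O-] | intermediate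
13 | kimcuongin, 1-(7-methoxy-2-oxo-2H-chromen-8-yl)-3-methyl-1-oxobut-2-en-2-yl 3-methylbut-2-enoate | COc1ccc2ccc(=O)oc2c1C(=O)C(OC(=O)C=C(C)C)=C(C)C | target

**Step count**

Total steps: 6. Longest linear sequence: 6 steps (1 to 13).

**Steps most likely to fail**

Step 5 (acylation of the carbinol of 10). The hydroxyl sits between a ketone and a quaternary nitro carbon, so acyl transfer may be slow. Under base the alkoxide may fragment by retro-nitroaldol before it is acylated. The acid chloride may also lose HCl to a vinylketene and deliver the ester with its double bond out of conjugation. The fallback sets out from 8 and comes back at 13; it replaces steps 4 to 6 and leaves the nitro chemistry altogether. Isopropenylmagnesium bromide (1.05 equiv) would be added to dry 8 in THF at −78 °C. The formyl group should be attacked in preference to the flanked aryl ketone and the lactone, giving racemic 8-(2-hydroxy-3-methylbut-3-enoyl)-7-methoxy-2H-chromen-2-one F1. This less hindered allylic alcohol cannot fragment and would be acylated with 11 (pyridine, DMAP cat., CH2Cl2) to racemic 1-(7-methoxy-2-oxo-2H-chromen-8-yl)-3-methyl-1-oxobut-3-en-2-yl 3-methylbut-2-enoate F2. Catalytic DBU in CH2Cl2 should then move the β,γ double bond into conjugation with the ketone through the dienolate, giving 13.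

Step 2 (key step). The phenol of 3 is hydrogen-bonded to two carbonyl groups and flanked on both sides, so its addition to the cumulated ylide may be slow enough for self-condensation or hydrolysis of 4 to compete. Olefination at the acetyl group is the other possible leak. The fallback sets out from 3 and comes back at 6. An intermolecular Wittig reaction of 3 with ethyl (triphenylphosphoranylidene)acetate in toluene at 80 °C, selective for the aldehyde, would give ethyl (E)-3-(3-acetyl-2-hydroxy-4-methoxyphenyl)prop-2-enoate F3. Heating F3 in N,N-diethylaniline at reflux (or irradiation at 350 nm in MeCN) should bring about E to Z isomerisation and lactonisation with loss of ethanol, giving 6.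

Step 1 (formylation). Chelation of magnesium between the phenoxide and the acetyl oxygen may lower the nucleophilicity of the ring and hinder delivery of formaldehyde to C3'. Aldol-type hydroxymethylation at the acetyl methyl group and incomplete conversion are the likely consequences. The fallback sets out from 1 and comes back at 3, bringing in the formyl carbon by a sigmatropic route. O-Allylation (allyl bromide, K2CO3, DMF) would give 1-[2-methoxy-6-(prop-2-en-1-yloxy)phenyl]ethan-1-one F4. Aromatic Claisen rearrangement (N,N-diethylaniline, 200 °C) can only go to the free ortho carbon and would give 1-[2-hydroxy-6-methoxy-3-(prop-2-en-1-yl)phenyl]ethan-1-one F5. Double-bond migration with RuHCl(CO)(PPh3)3 (cat.) in toluene at 80 °C would give 1-{2-hydroxy-6-methoxy-3-[(E)-prop-1-en-1-yl]phenyl}ethan-1-one F6. Lemieux–Johnson cleavage (OsO4 cat., NaIO4, 2,6-lutidine, dioxane–H2O) would then give 3.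

**Further compounds**

F1 | step 5 | racemic 8-(2-hydroxy-3-methylbut-3-enoyl)-7-methoxy-2H-chromen-2-one | COc1ccc2ccc(=O)oc2c1C(=O)C(O)C(C)=C
F2 | step 5 | racemic 1-(7-methoxy-2-oxo-2H-chromen-8-yl)-3-methyl-1-oxobut-3-en-2-yl 3-methylbut-2-enoate | COc1ccc2ccc(=O)oc2c1C(=O)C(OC(=O)C=C(C)C)C(C)=C
F3 | step 2 | ethyl (E)-3-(3-acetyl-2-hydroxy-4-methoxyphenyl)prop-2-enoate | CCOC(=O)/C=C/c1ccc(OC)c(C(C)=O)c1O
F4 | step 1 | 1-[2-methoxy-6-(prop-2-en-1-yloxy)phenyl]ethan-1-one | CC(=O)c1c(OCC=C)cccc1OC
F5 | step 1 | 1-[2-hydroxy-6-methoxy-3-(prop-2-en-1-yl)phenyl]ethan-1-one | CC(=O)c1c(OC)ccc(CC=C)c1O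
F6 | step 1 | 1-{2-hydroxy-6-methoxy-3-[(E)-prop-1-en-1-yl]phenyl}ethan-1-one | CC(=O)c1c(OC)ccc(/C=C/C)c1O
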